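**Retrosynthetic overview**

- The strategy rests on the C6 hydroxyl of benzofuran ring A. C6 lies two bonds from C7a, so C7 and C6 are traced back to a ketene carbon pair on furan C7a, and C4 and C5 to a vinyl group on the neighbouring furan carbon C3a.
- Ring A is therefore made last, from a 2-(diazoacetyl)-3-vinyl-5-arylfuran: Wolff rearrangement forms C7–C7a, and 6π closure of the ketene onto the vinyl group forms C5–C6. Removal of the two MOM groups then gives the target.
- The diazoketone comes from the corresponding methyl furoate. The furan C5–aryl bond is made by metalation of methyl 3-vinylfuran-2-carboxylate and Negishi coupling with a 2,6-diprenylated aryl chloride.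
- The aryl chloride comes from 5-chlororesorcinol (MOM protection, double bromination beside chlorine, two bromine–magnesium exchange/prenylation cycles). The furan comes from 3-bromofuran-2-carboxylic acid (esterification, Suzuki vinylation).
- Ring order: the resorcinol ring and the furan are bought; ring A is the only ring constructed.

Key step: step 10

Remark on the chemistry: the target has no stereocentre and no stereogenic double bond. 5-Chlororesorcinol is taken as commercially available, and its chlorine marks the carbon that will carry the benzofuran.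

**Route**

Step 1
Reactants: 1 5-chlororesorcinol
Product: 2 1-chloro-3,5-bis(methoxymethoxy)benzene
Conditions: MOMCl (2.5 equiv), i-Pr2NEt (3 equiv), CH2Cl2, 0 °C to rt
Reagents that add atoms: chloromethyl methyl ether, COCCl
Why: O-alkylation of both phenols with the chloromethyl ether masks them as acetals that should survive the later organometallic, basic and photochemical steps.

Step 2
Reactants: 2 1-chloro-3,5-bis(methoxymethoxy)benzene
Product: 3 2,4-dibromo-3-chloro-1,5-bis(methoxymethoxy)benzene
Conditions: NBS (2.1 equiv), MeCN, 0 °C to rt, dark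
Reagents that add atoms: N-bromosuccinimide, O=C1CCC(=O)N1Br
Why: Electrophilic aromatic bromination should go twice to the two equivalent carbons flanking chlorine, each para to one OMOM group and ortho to the other (the usual site in 5-substituted resorcinol diethers), whereas the carbon between the two OMOM groups is only ortho-activated and more shielded.

Step 3
Reactants: 3 2,4-dibromo-3-chloro-1,5-bis(methoxymethoxy)benzene; 4 prenyl bromide
Product: 6 2-bromo-3-chloro-1,5-bis(methoxymethoxy)-4-(3-methylbut-2-en-1-yl)benzene, via arylmagnesium chloride 5 (not isolated)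
Conditions: i-PrMgCl·LiCl (1.1 equiv), THF, −15 to 0 °C; then CuBr·SMe2 (10 mol%), prenyl bromide (1.3 equiv), −15 °C to rt
Reagents that add atoms: prenyl bromide, CC(C)=CCBr
Why: Bromine–magnesium exchange is fast at a C–Br bond flanked by a chelating OMOM group and an electron-withdrawing chlorine and stops after one exchange, the ortho-chloro Grignard reagent is stable at these temperatures, and copper-catalysed allylic substitution on prenyl bromide should occur at the unhindered primary carbon (SN2) to give the linear prenyl group.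

Step 4
Reactants: 6 2-bromo-3-chloro-1,5-bis(methoxymethoxy)-4-(3-methylbut-2-en-1-yl)benzene; 4 prenyl bromide
Product: 8 3-chloro-1,5-bis(methoxymethoxy)-2,4-bis(3-methylbut-2-en-1-yl)benzene, via arylmagnesium chloride 7 (not isolated)
Conditions: i-PrMgCl·LiCl (1.2 equiv), THF, −15 °C to rt; then CuBr·SMe2 (10 mol%), prenyl bromide (1.3 equiv), −15 °C to rt
Reagents that add atoms: prenyl bromide, CC(C)=CCBr
Why: The same bromine–magnesium exchange and copper-catalysed SN2 allylation is repeated on the remaining C–Br bond, which is again flanked by OMOM and chlorine, while the C–Cl bond is inert to the exchange reagent.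

Step 5
Reactants: 9 3-bromofuran-2-carboxylic acid
Product: 10 methyl 3-bromofuran-2-carboxylate
Conditions: MeI (1.5 equiv), K2CO3, DMF, rt
Reagents that add atoms: iodomethane, CI
Why: Carboxylate O-alkylation (SN2 on iodomethane) gives the ester, which tolerates the later amide-base metalation.

Step 6
Reactants: 10 methyl 3-bromofuran-2-carboxylate; 11 4,4,5,5-tetramethyl-2-vinyl-1,3,2-dioxaborolane
Product: 12 methyl 3-ethenylfuran-2-carboxylate
Conditions: vinylboronate 11 (1.3 equiv), PdCl2(dppf) (3 mol%), K2CO3, 1,4-dioxane/H2O, 80 °C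
Reagents that add atoms: 4,4,5,5-tetramethyl-2-vinyl-1,3,2-dioxaborolane, C=CB1OC(C)(C)C(C)(C)O1
Why: Suzuki–Miyaura coupling at the activated C3–Br bond (ortho to the ester) installs the two carbons that become C4 and C5 of ring A.

Step 7
Reactants: 12 methyl 3-ethenylfuran-2-carboxylate; 8 3-chloro-1,5-bis(methoxymethoxy)-2,4-bis(3-methylbut-2-en-1-yl)benzene
Product: 15 methyl 5-[3,5-bis(methoxymethoxy)-2,6-bis(3-methylbut-2-en-1-yl)phenyl]-3-ethenylfuran-2-carboxylate, via furylmagnesium chloride 13 (not isolated), via furylzinc chloride 14 (not isolated)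
Conditions: 12 (1.4 equiv), TMPMgCl·LiCl (1.5 equiv), THF, −40 °C; ZnCl2 (1.6 equiv), −40 °C to rt; then 8 (1.0 equiv), Pd2(dba)3 (2 mol%), RuPhos (8 mol%), THF, 65 °C
Reagents that add atoms: none
Why: The hindered amide base should magnesiate the most acidic remaining furan C–H (C5, alpha to oxygen, the ester-adjacent carbon being blocked by the vinyl group) without attacking the ester, and after transmetalation to zinc a Negishi coupling with a bulky dialkylbiarylphosphine ligand, a combination suited to di-ortho-substituted aryl chlorides, joins furan C5 to the aryl carbon.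

Step 8
Reactants: 15 methyl 5-[3,5-bis(methoxymethoxy)-2,6-bis(3-methylbut-2-en-1-yl)phenyl]-3-ethenylfuran-2-carboxylate
Product: 16 5-[3,5-bis(methoxymethoxy)-2,6-bis(3-methylbut-2-en-1-yl)phenyl]-3-ethenylfuran-2-carboxylic acid
Conditions: LiOH·H2O (3 equiv), THF/MeOH/H2O, rt; then 1 M HCl to pH 4, 0 °C
Reagents that add atoms: lithium hydroxide, [Li+].[OH-]
Why: Saponification of the methyl ester, to which the MOM acetals, the alkenes and the biaryl bond are inert, with a cold and only weakly acidic work-up that leaves the acetals intact.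

Step 9
Reactants: 16 5-[3,5-bis(methoxymethoxy)-2,6-bis(3-methylbut-2-en-1-yl)phenyl]-3-ethenylfuran-2-carboxylic acid; 17 trimethylsilyldiazomethane
Product: 19 2-diazo-1-{5-[3,5-bis(methoxymethoxy)-2,6-bis(3-methylbut-2-en-1-yl)phenyl]-3-ethenylfuran-2-yl}ethan-1-one, via mixed carbonic anhydride 18 (not isolated)
Conditions: ClCO2Et (1.2 equiv), Et3N (1.3 equiv), THF, −15 °C; then TMSCHN2 (2.0 equiv, hexanes), MeCN, 0 °C to rt, dark; used promptly
Reagents that add atoms: trimethylsilyldiazomethane, C[Si](C)(C)C=[N+]=[N-]
Why: Activation as the mixed carbonic anhydride avoids HCl (which would endanger the MOM and prenyl groups), and C-acylation of trimethylsilyldiazomethane with loss of the silyl group gives the terminal diazoketone, as in the first stage of an Arndt–Eistert sequence.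

Step 10
Reactants: 19 2-diazo-1-{5-[3,5-bis(methoxymethoxy)-2,6-bis(3-methylbut-2-en-1-yl)phenyl]-3-ethenylfuran-2-yl}ethan-1-one
Product: 22 2-[3,5-bis(methoxymethoxy)-2,6-bis(3-methylbut-2-en-1-yl)phenyl]-1-benzofuran-6-ol, via furylketene 20 (not isolated), via 5H-benzofuran-6-one 21 (not isolated)
Conditions: hν (365 nm), degassed toluene (0.01 M), 25 °C; then 80 °C, dark
Reagents that add atoms: none
Why: Excitation of the s-Z diazoketone expels N2 with concerted 1,2-shift of the furyl group (photochemical Wolff rearrangement), so the former diazo carbon becomes C7 bonded to C7a and the former carbonyl carbon becomes the ketene carbon C6. The ketene C=C, the furan C7a=C3a bond and the vinyl group form a hexatriene held s-cis by the furan, and thermal disrotatory 6π electrocyclisation closes ring A by forming C5–C6; enolisation of the resulting 5H-benzofuran-6-one restores furan aromaticity and gives the free C6 phenol. The closest known reaction type is the dienylketene electrocyclisation that ends ketene-based aromatic annulations starting from aryl and heteroaryl diazoketones. No stereocentre is formed. The step needs the rearrangement to win over carbene addition to the vinyl and prenyl alkenes and over capture of the ketene by the phenol already formed; metal-free photolysis of the s-Z conformer favours the concerted shift, the ketene and vinyl group sit on adjacent ring carbons so closure is intramolecular, and high dilution should suppress ester formation.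

Step 11
Reactants: 22 2-[3,5-bis(methoxymethoxy)-2,6-bis(3-methylbut-2-en-1-yl)phenyl]-1-benzofuran-6-ol
Product: 23 mulberrofuran V
Conditions: HCl (1 M in MeOH), 25 to 40 °C, monitored closely
Reagents that add atoms: none
Why: Acid-catalysed transacetalisation to methanol releases both phenols, with dilute acid and mild temperature chosen so that protonation of the prenyl alkenes and chroman formation stay slow.

**Compound list**

1 | 5-chlororesorcinol (5-chlorobenzene-1,3-diol) | Oc1cc(O)cc(Cl)c1 | starting material
2 | 1-chloro-3,5-bis(methoxymethoxy)benzene | COCOc1cc(Cl)cc(OCOC)c1 | intermediate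
3 | 2,4-dibromo-3-chloro-1,5-bis(methoxymethoxy)benzene | COCOc1cc(OCOC)c(Br)c(Cl)c1Br | intermediate
4 | prenyl bromide (1-bromo-3-methylbut-2-ene) | CC(C)=CCBr | starting material
5 | [3-bromo-2-chloro-4,6-bis(methoxymethoxy)phenyl]magnesium chloride | COCOc1cc(OCOC)c([Mg]Cl)c(Cl)c1Br | intermediate
6 | 2-bromo-3-chloro-1,5-bis(methoxymethoxy)-4-(3-methylbut-2-en-1-yl)benzene | COCOc1cc(OCOC)c(CC=C(C)C)c(Cl)c1Br | intermediate
7 | [2-chloro-4,6-bis(methoxymethoxy)-3-(3-methylbut-2-en-1-yl)phenyl]magnesium chloride | COCOc1cc(OCOC)c([Mg]Cl)c(Cl)c1CC=C(C)C | intermediate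
8 | 3-chloro-1,5-bis(methoxymethoxy)-2,4-bis(3-methylbut-2-en-1-yl)benzene | COCOc1cc(OCOC)c(CC=C(C)C)c(Cl)c1CC=C(C)C | intermediate
9 | 3-bromofuran-2-carboxylic acid | O=C(O)c1occc1Br | starting material
10 | methyl 3-bromofuran-2-carboxylate | COC(=O)c1occc1Br | intermediate
11 | 4,4,5,5-tetramethyl-2-vinyl-1,3,2-dioxaborolane | C=CB1OC(C)(C)C(C)(C)O1 | starting material
12 | methyl 3-ethenylfuran-2-carboxylate | C=Cc1ccoc1C(=O)OC | intermediate
13 | [4-ethenyl-5-(methoxycarbonyl)furan-2-yl]magnesium chloride | C=Cc1cc([Mg]Cl)oc1C(=O)OC | intermediate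
14 | [4-ethenyl-5-(methoxycarbonyl)furan-2-yl]zinc chloride | C=Cc1cc([Zn]Cl)oc1C(=O)OC | intermediate
15 | methyl 5-[3,5-bis(methoxymethoxy)-2,6-bis(3-methylbut-2-en-1-yl)phenyl]-3-ethenylfuran-2-carboxylate | C=Cc1cc(oc1C(=O)OC)-c1c(CC=C(C)C)c(OCOC)cc(OCOC)c1CC=C(C)C | intermediate
16 | 5-[3,5-bis(methoxymethoxy)-2,6-bis(3-methylbut-2-en-1-yl)phenyl]-3-ethenylfuran-2-carboxylic acid | C=Cc1cc(oc1C(=O)O)-c1c(CC=C(C)C)c(OCOC)cc(OCOC)c1CC=C(C)C | intermediate
17 | trimethylsilyldiazomethane | C[Si](C)(C)C=[N+]=[N-] | starting material
18 | ethyl carbonic anhydride of acid 16 | C=Cc1cc(oc1C(=O)OC(=O)OCC)-c1c(CC=C(C)C)c(OCOC)cc(OCOC)c1CC=C(C)C | intermediate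
19 | 2-diazo-1-{5-[3,5-bis(methoxymethoxy)-2,6-bis(3-methylbut-2-en-1-yl)phenyl]-3-ethenylfuran-2-yl}ethan-1-one | C=Cc1cc(oc1C(=O)C=[N+]=[N-])-c1c(CC=C(C)C)c(OCOC)cc(OCOC)c1CC=C(C)C | intermediate
20 | 2-{5-[3,5-bis(methoxymethoxy)-2,6-bis(3-methylbut-2-en-1-yl)phenyl]-3-ethenylfuran-2-yl}ethen-1-one (ketene) | C=Cc1cc(oc1C=C=O)-c1c(CC=C(C)C)c(OCOC)cc(OCOC)c1CC=C(C)C | intermediate
21 | 2-[3,5-bis(methoxymethoxy)-2,6-bis(3-methylbut-2-en-1-yl)phenyl]-5H-1-benzofuran-6-one | O=C1CC=C2C=C(OC2=C1)-c1c(CC=C(C)C)c(OCOC)cc(OCOC)c1CC=C(C)C | intermediate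
22 | 2-[3,5-bis(methoxymethoxy)-2,6-bis(3-methylbut-2-en-1-yl)phenyl]-1-benzofuran-6-ol | CC(C)=CCc1c(OCOC)cc(OCOC)c(CC=C(C)C)c1-c1cc2ccc(O)cc2o1 | intermediate
23 | mulberrofuran V, 5-(6-hydroxy-1-benzofuran-2-yl)-4,6-bis(3-methylbut-2-en-1-yl)benzene-1,3-diol | CC(C)=CCc1c(O)cc(O)c(CC=C(C)C)c1-c1cc2ccc(O)cc2o1 | target

**Step count**

Total steps: 11. Longest linear sequence: 9 steps (steps 1–4 and 7–11, from 5-chlororesorcinol); the furan branch contributes steps 5 and 6.

**Steps most likely to fail**

Step 10. Nitrogen loss may proceed through a free carbene that adds to the neighbouring vinyl group, or the ketene may be acylating the phenol already formed instead of cyclising. Fallback: setting out from 19, the Wolff rearrangement is run with PhCO2Ag and Et3N in THF/H2O so that the ketene is trapped at once by water (Arndt–Eistert homologation) to give 2-{5-[3,5-bis(methoxymethoxy)-2,6-bis(3-methylbut-2-en-1-yl)phenyl]-3-ethenylfuran-2-yl}acetic acid F1. Heating F1 with Ac2O and NaOAc regenerates the ketene from the mixed anhydride under conditions where the phenol is acetylated as soon as it forms, giving 2-[3,5-bis(methoxymethoxy)-2,6-bis(3-methylbut-2-en-1-yl)phenyl]-1-benzofuran-6-yl acetate F2. K2CO3 in MeOH cleaves the acetate and the route is rejoined at 22.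

Step 7. Oxidative addition into the doubly ortho-substituted C–Cl bond may be slower than protonation or homocoupling of the furylzinc reagent at the temperature required. Fallback: setting out from 12, the magnesiated furan 13 is quenched with 2-isopropoxy-4,4,5,5-tetramethyl-1,3,2-dioxaborolane to give the isolable boronate methyl 3-ethenyl-5-(4,4,5,5-tetramethyl-1,3,2-dioxaborolan-2-yl)furan-2-carboxylate F3. This stable nucleophile is coupled with 8 under Suzuki–Miyaura conditions (Pd(OAc)2, SPhos, K3PO4, toluene/H2O, 90 °C), which allow longer reaction times, and the route is rejoined at 15.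

Step 11. Protonation of a prenyl alkene by the Brønsted acid, followed by capture of the cation by the adjacent freed phenol, would close a chroman ring. Fallback: setting out from 22, the acetals are exchanged for silyl ethers without any protic acid using TMSOTf and 2,2'-bipyridyl in CH2Cl2 at 0 °C, giving the tris(trimethylsilyl) ether of mulberrofuran V F4. Its silyl groups are hydrolysed with K2CO3 in THF/H2O at rt, and the route is rejoined at 23.

**Further compounds**

F1 | step 10 | 2-{5-[3,5-bis(methoxymethoxy)-2,6-bis(3-methylbut-2-en-1-yl)phenyl]-3-ethenylfuran-2-yl}acetic acid | C=Cc1cc(oc1CC(=O)O)-c1c(CC=C(C)C)c(OCOC)cc(OCOC)c1CC=C(C)C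
F2 | step 10 | 2-[3,5-bis(methoxymethoxy)-2,6-bis(3-methylbut-2-en-1-yl)phenyl]-1-benzofuran-6-yl acetate | CC(=O)Oc1ccc2cc(oc2c1)-c1c(CC=C(C)C)c(OCOC)cc(OCOC)c1CC=C(C)C
F3 | step 7 | methyl 3-ethenyl-5-(4,4,5,5-tetramethyl-1,3,2-dioxaborolan-2-yl)furan-2-carboxylate | C=Cc1cc(oc1C(=O)OC)B1OC(C)(C)C(C)(C)O1
F4 | step 11 | tris(trimethylsilyl) ether of mulberrofuran V | CC(C)=CCc1c(O[Si](C)(C)C)cc(O[Si](C)(C)C)c(CC=C(C)C)c1-c1cc2ccc(O[Si](C)(C)C)cc2o1
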